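**Conventions and one assumption.** Flavan numbering is used inside each unit (O1, C2, C3, C4, C4a, C5–C8, C8a; ring B atoms primed). The top unit is the one whose C4 is bonded to C8 of the middle unit; the middle unit's C4 is bonded to C6 of the lower unit. α is the face of ring C that carries the 2-aryl group in epicatechin, β the opposite face. Bn = benzyl, TBS = tert-butyldimethylsilyl, TIPS = triisopropylsilyl. Assumption: the benzylated building blocks 5, 13 and 23 are bought as such, which shortens the route without touching the strategy.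

## Analysis of the target

Compound 29 is a linear trimer of flavan-3-ols, each a chroman (rings A and C) with a catechol ring B on C2: the top and middle units are epicatechin 3-O-gallates and the lower unit is catechin with a free 3-OH. C4 of the top unit is bonded to C8 of the middle unit and C4 of the middle unit to C6 of the lower unit. There are eight stereocentres, C2, C3 and C4 in each upper unit and C2 and C3 in the lower one. In the upper units the 2-aryl group and O3 are cis (both α) and the C4–aryl bond is β, trans to O3, whereas in the lower unit the aryl group is α and the hydroxyl β (2R,3S, trans). Eighteen phenolic hydroxyls, two gallate esters and two doubly benzylic interflavan bonds make the compound sensitive to air, to acid (loss or scrambling of units) and to base (epimerisation at C2, ester cleavage), so it must be set free last and close to neutrality. The hard points are the 4→6 linkage, which a flavan nucleophile avoids because its C8 is more reactive, the β configuration of both interflavan bonds, and the distinction of three secondary hydroxyls, two acylated and one free. The strategy rests on the lower unit: C2 and C3 are neighbouring oxygen-bearing carbons that can both be carbonyl carbons, and O1 sits on C8a, which is para to C6. If ring A of the lower unit is joined to the middle unit para to a phenolic oxygen, and this oxygen is acylated with the ring B acid while the ortho carbon carries a CH2CHO chain, closure of the C2–C3 bond can give only the 4→6 isomer.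

## Retrosynthetic reasoning

29 from 28. All nineteen O–benzyl bonds and the two aryl C–Br bonds are cut in one operation. Benzyl protects every phenol and the lower O3, and bromine caps the two ring A carbons that must not react, so one buffered hydrogenolysis unveils the whole polyphenol.

28 from 25 and 27. The C4(top)–C8(middle) bond is cut last, because the whole top unit, with C2, C3 and its gallate in place, can then come from 1 and the two halves are joined in one convergent step. The forward reaction has to ionise the 4-alkoxy group of 27 and let C8 of the middle unit of 25 attack the β face. The 3-O-acyl group of 27 lies on the α face and can bridge to C4, which supports that course. Bromine at C8 of 27 keeps the donor from adding to itself, and bromine at the lower C8 of 25 removes the only other ring A carbon of similar reactivity.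

27 from 26 from 3 and 24. The C8–Br bond and then the gallate ester C–O bond of the top unit are cut. Alcohol 3 has a single hydroxyl, so one equivalent of chloride 24, made from acid 23, places this gallate without ambiguity.

25 from 22 and 24, and 22 from 21. The gallate ester C–O bond of the middle unit is cut, then the O–Si bond. In 22 only the middle 3-hydroxyl is free, because it was a silyl ether in 21 while the lower O3 was a benzyl ether. The protecting groups therefore decide where this gallate goes, and each ester is made on a compound with one free hydroxyl.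

21 from 20 from 18. After the benzyl ether is removed, the C3–O and C2–H bonds of the lower unit are cut back to the C2=C3 enol ether. A syn addition of hydrogen and oxygen across this bond gives the 2,3-trans pattern by itself, and only the face has to be chosen by the reagent.

18 from 17 (key disconnection). C2=C3 is cut into an aldehyde carbon (C3) and the carbonyl carbon of an aryl ester (C2). The cut is made here, and not at C4–C4a or O1–C2, because the two carbons have the same polarity and are held in a 1,6-relationship by the ester oxygen that is already O1. One acylation then brings in ring B and one reductive coupling closes ring C, and the 4→6 regiochemistry is fixed beforehand.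

17 from 15 from 12 and 14. The aldehyde goes back to a C-allyl group (oxidative cleavage of C=C), and the ester O–C(=O) bond goes back to phenol 12 and chloride 14, made from acid 13.

12 from 11 from 10. The C–Br bond and then the O–Si bond are cut. Bromine is put in while the lower ring is a free phenol with a single open carbon next to the hydroxyl, so its position is not in doubt.

10 from 4 and 9. The C4(middle)–aryl bond is cut, which lets the middle unit come from 1 as well. The forward reaction needs attack of arene 9 through the carbon between its two benzyloxy groups, para to the silyloxy group, on the β face of the C4 cation from 4.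

9 from 8 from 6 from 5. The O–Si bond, then the allyl C–C bond (a [3,3] shift from the O-allyl ether through dienone 7) and the O–allyl bond are cut. Both ortho carbons of 6 are equivalent, so the rearrangement has one outcome.

4 from 3 from 2 from 1. The O–Si bond of 4, the C4–O bond of 3 and the four phenolic O–benzyl bonds of 2 lead back to (−)-epicatechin 1. Alcohol 3 is the branch point: silylated it becomes the middle-unit donor 4, acylated and brominated it becomes the top-unit donor 27, so 1 supplies C2 and C3 of both upper units.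

## Alternatives that were turned down

Alternative 1: The top unit's ring C is opened at O1–C8a. The forward key step is a Baeyer–Villiger oxidation of indanone A1: the electron-rich ring A carbon migrates from the carbonyl carbon to oxygen and the five-membered ketone becomes the six-membered lactone A2.
- For it: the C4(top)–C8(middle) bond already exists in A1, so the 4→8 regiochemistry cannot go wrong, and aryl migration is the expected sense.
- Against it: A2 is only a 4-aryl-dihydrocoumarin. The 2-aryl group, the 3-oxygen and the 2,3-cis relationship still have to be built on the lactone, and the C4 stereocentre of A1 has to be made by asymmetric synthesis next to a chiral middle unit. A peracid is also an uncomfortable reagent for five benzyloxy-substituted rings and an acid-labile 4-acetal.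
- Comparison: on regiocontrol of the upper linkage it is stronger than the chosen route, which needs two bromine caps and the innate C8 preference. The chosen route in return takes the top unit complete from 1, gallate included, and adds it in one step.

Alternative 2: The middle unit's ring C is opened at C4–C4a. In the forward step ring A of aryl ether A3 attacks the epoxide carbon that bears the lower-unit aryl group (6-endo opening) and gives A4, which is the same compound as 22.
- For it: the lower unit is natural catechin, so its two stereocentres are inherited and no asymmetric hydroboration is needed. The 4→6 linkage is fixed before ring closure, anti opening of the trans epoxide gives the 3,4-trans relationship, and the product would join the chosen route at 22.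
- Against it: the epoxide carbon carries a 2,6-dialkoxyaryl group and will open through a free cation, so the transfer of configuration to C4 is not assured. C6 of catechin has to be functionalised against its own C8 preference. All three stereocentres of the middle unit (the benzylic ether carbon and the epoxide) must be made by synthesis, the ether on an electron-rich benzylic carbon being prone to racemisation.
- Comparison: it is at least as good for the lower unit. The chosen route has to create only the two lower-unit centres by reagent control and uses 1 for both upper units.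

Alternative 3: The lower unit's ring C is opened at C4–C4a. In the forward step the ring A carbon ortho to the ether oxygen of A5 attacks the terminal epoxide carbon and gives A6, which is the same compound as 20.
- For it: C2 and C3 are set before ring closure by dependable asymmetric epoxidation chemistry, and the product enters the chosen route directly at 20.
- Against it: the ether between the benzylic C2 and a hindered bromophenol must be formed with full stereochemical fidelity on a carbon that ionises easily. The cyclisation must go 6-endo at a primary carbon against 5-exo attack at the internal carbon. The Lewis acid it needs threatens the benzylic C2–O bond and the interflavan bond, and the attacking arene carbon is deactivated by the meta bromine.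
- Comparison: on stereocontrol of the lower unit it is stronger than the chosen route, which has to rely on a chiral borane after ring closure. The chosen route offers a ring closure between two carbonyl groups that are assembled by a simple acylation and joined under non-acidic, reductive conditions.

Key step: step 13

## Route

Step 1
Reactants: 1 (−)-epicatechin
Product: 2 5,7,3',4'-tetra-O-benzyl-(−)-epicatechin
Conditions: BnBr (4.4 equiv), K2CO3, DMF, 0 °C → rt
Reagents that add atoms: benzyl bromide, BrCc1ccccc1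
Why: Williamson etherification; carbonate deprotonates only the four phenols, the secondary alcohol stays free, and the mild base should leave the C2 configuration untouched.

Step 2
Reactants: 2 5,7,3',4'-tetra-O-benzyl-(−)-epicatechin
Product: 3 4β-(2-ethoxyethoxy)-5,7,3',4'-tetra-O-benzylepicatechin (2,3-cis, 3,4-trans, 3-OH free)
Conditions: DDQ, 2-ethoxyethanol, CH2Cl2, rt
Reagents that add atoms: 2-ethoxyethanol, CCOCCO
Why: Benzylic oxidation by hydride abstraction; the C4 cation, stabilised by the 5- and 7-alkoxy groups, is trapped by the alcohol on the β face, away from the α-oriented hydroxyl and aryl groups, and the non-benzylic secondary alcohol is not oxidised by the quinone.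

Step 3
Reactants: 3 4β-(2-ethoxyethoxy)-5,7,3',4'-tetra-O-benzylepicatechin
Product: 4 4β-(2-ethoxyethoxy)-3-O-TBS-5,7,3',4'-tetra-O-benzylepicatechin
Conditions: TBSCl, imidazole, DMF, rt → 40 °C
Reagents that add atoms: tert-butyldimethylsilyl chloride, CC(C)(C)[Si](C)(C)Cl
Why: Standard silylation of the only free hydroxyl under acid-free conditions that leave the 4-ether alone; the silyl ether keeps this oxygen distinct from the lower O3 and shields the α face of C4.

Step 4
Reactants: 5 3,5-bis(benzyloxy)phenol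
Product: 6 1-(allyloxy)-3,5-bis(benzyloxy)benzene
Conditions: allyl bromide, K2CO3, acetone, reflux
Reagents that add atoms: allyl bromide, C=CCBr
Why: Williamson O-allylation of a phenol.

Step 5
Reactants: 6 1-(allyloxy)-3,5-bis(benzyloxy)benzene
Product: 8 2-allyl-3,5-bis(benzyloxy)phenol, via dienone 7 (not isolated)
Conditions: PhNEt2, 190 °C
Reagents that add atoms: none
Why: Aromatic Claisen rearrangement; the two ortho carbons are equivalent, so the [3,3] shift gives one dienone, which tautomerises to the phenol.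

Step 6
Reactants: 8 2-allyl-3,5-bis(benzyloxy)phenol
Product: 9 [2-allyl-3,5-bis(benzyloxy)phenoxy]triisopropylsilane
Conditions: TIPSCl, imidazole, DMAP (cat.), DMF, 40 °C
Reagents that add atoms: triisopropylsilyl chloride, CC(C)[Si](Cl)(C(C)C)C(C)C
Why: Silylation of the phenol; the bulky silyl group, pushed by the ortho allyl group toward the other ortho carbon, is meant to screen that carbon in the next step.

Step 7
Reactants: 4 4β-(2-ethoxyethoxy)-3-O-TBS-5,7,3',4'-tetra-O-benzylepicatechin; 9 [2-allyl-3,5-bis(benzyloxy)phenoxy]triisopropylsilane (3 equiv)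
Product: 10 4β-[3-allyl-2,6-bis(benzyloxy)-4-(triisopropylsilyloxy)phenyl]-3-O-TBS-5,7,3',4'-tetra-O-benzylepicatechin
Conditions: TMSOTf (0.2 equiv), CH2Cl2, −78 °C → −40 °C
Reagents that add atoms: none
Why: Friedel–Crafts-type arylation through the C4 cation; of the two free carbons of 9 the one between the benzyloxy groups, para to the silyloxy group, should react because the other is screened by the triisopropylsilyl group, and the excess of 9 should outrun C8 of 4. Attack on the β face, anti to the 3-silyloxy and 2-aryl groups, sets C4 of the middle unit.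

Step 8
Reactants: 10 4β-[3-allyl-2,6-bis(benzyloxy)-4-(triisopropylsilyloxy)phenyl]-3-O-TBS-5,7,3',4'-tetra-O-benzylepicatechin
Product: 11 4β-[3-allyl-2,6-bis(benzyloxy)-4-hydroxyphenyl]-3-O-TBS-5,7,3',4'-tetra-O-benzylepicatechin
Conditions: TBAF (1.1 equiv), THF, 0 °C
Reagents that add atoms: none
Why: Fluoride cleaves the aryl silyl ether (a phenoxide leaving group) far faster than the hindered secondary alkyl TBS ether, so only the phenol is freed.

Step 9
Reactants: 11 4β-[3-allyl-2,6-bis(benzyloxy)-4-hydroxyphenyl]-3-O-TBS-5,7,3',4'-tetra-O-benzylepicatechin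
Product: 12 4β-[3-allyl-5-bromo-2,6-bis(benzyloxy)-4-hydroxyphenyl]-3-O-TBS-5,7,3',4'-tetra-O-benzylepicatechin
Conditions: NBS (1.0 equiv), i-Pr2NH (0.1 equiv), CH2Cl2, −78 °C → −20 °C
Reagents that add atoms: N-bromosuccinimide, O=C1CCC(=O)N1Br
Why: Amine-mediated ortho-bromination of a phenol; the N-bromoamine formed in the flask is a weak electrophile that should spare the aryl ethers of the middle unit and the alkene and is delivered by hydrogen bonding to the only free carbon next to the hydroxyl. This bromine ends up at C8 of the lower unit and blocks it.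

Step 10
Reactants: 13 3,4-bis(benzyloxy)benzoic acid
Product: 14 3,4-bis(benzyloxy)benzoyl chloride
Conditions: (COCl)2, DMF (cat.), CH2Cl2, 0 °C → rt
Reagents that add atoms: oxalyl chloride, ClC(=O)C(Cl)=O
Why: Standard conversion of an acid into its chloride; volatile by-products only, so 14 is used crude.

Step 11
Reactants: 12 4β-[3-allyl-5-bromo-2,6-bis(benzyloxy)-4-hydroxyphenyl]-3-O-TBS-5,7,3',4'-tetra-O-benzylepicatechin; 14 3,4-bis(benzyloxy)benzoyl chloride
Product: 15 4β-{3-allyl-5-bromo-2,6-bis(benzyloxy)-4-[3,4-bis(benzyloxy)benzoyloxy]phenyl}-3-O-TBS-5,7,3',4'-tetra-O-benzylepicatechin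
Conditions: Et3N, DMAP, CH2Cl2, 0 °C → rt
Reagents that add atoms: none
Why: DMAP-catalysed O-acylation of the only free hydroxyl; the acyl carbon becomes C2 and the phenol oxygen O1 of the lower unit.

Step 12
Reactants: 15 4β-{3-allyl-5-bromo-2,6-bis(benzyloxy)-4-[3,4-bis(benzyloxy)benzoyloxy]phenyl}-3-O-TBS-5,7,3',4'-tetra-O-benzylepicatechin
Product: 17 4β-{3-bromo-2,6-bis(benzyloxy)-4-[3,4-bis(benzyloxy)benzoyloxy]-5-(2-oxoethyl)phenyl}-3-O-TBS-5,7,3',4'-tetra-O-benzylepicatechin, via vicinal diol 16 (not isolated)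
Conditions: OsO4 (cat.), NaIO4, 2,6-lutidine, dioxane/H2O, rt
Reagents that add atoms: osmium tetroxide, O=[Os](=O)(=O)=O; sodium periodate, [Na+].[O-][I](=O)(=O)=O; water, O
Why: Lemieux–Johnson oxidation: catalytic dihydroxylation of the only alkene and periodate cleavage of the diol in the same flask; 2,6-lutidine keeps the medium near neutral so that the aryl ester and the arylacetaldehyde, which is used at once, survive.

Step 13
Reactants: 17 4β-{3-bromo-2,6-bis(benzyloxy)-4-[3,4-bis(benzyloxy)benzoyloxy]-5-(2-oxoethyl)phenyl}-3-O-TBS-5,7,3',4'-tetra-O-benzylepicatechin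
Product: 18 3-O-TBS-5,7,3',4'-tetra-O-benzylepicatechin-(4β→6)-8-bromo-5,7-bis(benzyloxy)-2-[3,4-bis(benzyloxy)phenyl]-4H-chromene
Conditions: TiCl3, Zn dust, DME, reflux; 17 added slowly (high dilution); basic work-up
Reagents that add atoms: none
Why: Zinc reduces TiCl3 to low-valent titanium, which transfers an electron to the aldehyde, the more easily reduced of the two carbonyl groups; the titanium-bound ketyl carbon (future C3) adds to the carbonyl carbon of the neighbouring aryl ester (future C2), and the oxophilic metal then removes both oxygens of the titanium diolate to leave the C2=C3 enol ether. The closest known reaction type is the McMurry-type intramolecular oxo-ester coupling, which turns keto esters into cyclic enol ethers and ortho-acyloxyaryl carbonyl compounds into benzofurans. Ring C of the lower unit closes by 6-exo-trig attack on the ester carbonyl, whose oxygen lies outside the new ring. No stereocentre is formed. The step needs the intramolecular aldehyde–ester coupling to win over aldehyde–aldehyde pinacol coupling, which the ortho relationship of the two groups and slow addition at high dilution should secure, and it needs the benzyl ethers, the silyl ether and the aryl bromide to stay untouched, which is expected because none of them is a carbonyl group. Regiochemistry is not at stake: only the oxygen para to the interflavan carbon is acylated and only its ortho carbon bears the acetaldehyde chain, so the product can only be the 4→6-linked chromene. A basic, non-aqueous work-up protects the acid-sensitive enol ether.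

Step 14
Reactants: 18 3-O-TBS-5,7,3',4'-tetra-O-benzylepicatechin-(4β→6)-8-bromo-5,7-bis(benzyloxy)-2-[3,4-bis(benzyloxy)phenyl]-4H-chromene
Product: 20 3-O-TBS-5,7,3',4'-tetra-O-benzylepicatechin-(4β→6)-8-bromo-5,7,3',4'-tetra-O-benzyl-(2R,3S)-catechin (lower 3-OH free), via alkylborane 19 (not isolated)
Conditions: IpcBH2 from (+)-α-pinene, THF, −25 °C → 0 °C; then NaOH, H2O2, 0 °C → rt
Reagents that add atoms: hydrogen peroxide, OO; monoisopinocampheylborane, [BH2][C@@H]1C[C@@H]2C[C@H]([C@H]1C)C2(C)C
Why: Asymmetric hydroboration–oxidation: boron adds to C3 (β to the enol ether oxygen and to the aryl group) and hydrogen to C2 from the same face, so oxidation with retention gives the 2,3-trans alcohol. The face is chosen by the terpene group on boron; by analogy with 1-arylcycloalkenes, which this borane turns into (1S,2R)-trans-2-arylcycloalkanols, the (2R,3S) unit is expected, the remote middle unit exerting no bias.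

Step 15
Reactants: 20 3-O-TBS-5,7,3',4'-tetra-O-benzylepicatechin-(4β→6)-8-bromo-5,7,3',4'-tetra-O-benzyl-(2R,3S)-catechin
Product: 21 3-O-TBS-5,7,3',4'-tetra-O-benzylepicatechin-(4β→6)-8-bromo-3,5,7,3',4'-penta-O-benzylcatechin
Conditions: NaH, BnBr, Bu4NI (cat.), DMF, 0 °C → rt
Reagents that add atoms: benzyl bromide, BrCc1ccccc1
Why: Williamson benzylation of the only free hydroxyl; as a benzyl ether the lower O3 stays masked during both galloylations and is freed in the final hydrogenolysis.

Step 16
Reactants: 21 3-O-TBS-5,7,3',4'-tetra-O-benzylepicatechin-(4β→6)-8-bromo-3,5,7,3',4'-penta-O-benzylcatechin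
Product: 22 5,7,3',4'-tetra-O-benzylepicatechin-(4β→6)-8-bromo-3,5,7,3',4'-penta-O-benzylcatechin (middle 3-OH free)
Conditions: TBAF, THF, rt → 45 °C
Reagents that add atoms: none
Why: Fluoride-induced cleavage of the secondary silyl ether; benzyl ethers, the aryl bromide and the interflavan bond are inert to fluoride, so the middle 3-hydroxyl becomes the only free hydroxyl.

Step 17
Reactants: 23 3,4,5-tris(benzyloxy)benzoic acid
Product: 24 3,4,5-tris(benzyloxy)benzoyl chloride
Conditions: (COCl)2, DMF (cat.), CH2Cl2, 0 °C → rt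
Reagents that add atoms: oxalyl chloride, ClC(=O)C(Cl)=O
Why: Standard conversion of an acid into its chloride; the crude chloride is divided between steps 18 and 19.

Step 18
Reactants: 22 5,7,3',4'-tetra-O-benzylepicatechin-(4β→6)-8-bromo-3,5,7,3',4'-penta-O-benzylcatechin; 24 3,4,5-tris(benzyloxy)benzoyl chloride
Product: 25 5,7,3',4'-tetra-O-benzyl-3-O-[3,4,5-tris(benzyloxy)benzoyl]epicatechin-(4β→6)-8-bromo-3,5,7,3',4'-penta-O-benzylcatechin
Conditions: Et3N, DMAP, CH2Cl2, rt → 40 °C
Reagents that add atoms: none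
Why: DMAP-catalysed acylation of the single, hindered secondary hydroxyl; the lower O3 is a benzyl ether, so the gallate can only go to the middle unit.

Step 19
Reactants: 3 4β-(2-ethoxyethoxy)-5,7,3',4'-tetra-O-benzylepicatechin; 24 3,4,5-tris(benzyloxy)benzoyl chloride
Product: 26 4β-(2-ethoxyethoxy)-5,7,3',4'-tetra-O-benzyl-3-O-[3,4,5-tris(benzyloxy)benzoyl]epicatechin
Conditions: Et3N, DMAP, CH2Cl2, 0 °C → rt
Reagents that add atoms: none
Why: DMAP-catalysed acylation of the only free hydroxyl under basic conditions that do not ionise the 4-ether; this puts the top-unit gallate in place before the interflavan bond is made.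

Step 20
Reactants: 26 4β-(2-ethoxyethoxy)-5,7,3',4'-tetra-O-benzyl-3-O-[3,4,5-tris(benzyloxy)benzoyl]epicatechin
Product: 27 8-bromo-4β-(2-ethoxyethoxy)-5,7,3',4'-tetra-O-benzyl-3-O-[3,4,5-tris(benzyloxy)benzoyl]epicatechin
Conditions: NBS, CH2Cl2, −78 °C → 0 °C
Reagents that add atoms: N-bromosuccinimide, O=C1CCC(=O)N1Br
Why: Electrophilic aromatic bromination at C8, the most nucleophilic and least hindered ring A carbon (C6 lies between two benzyloxy groups); the acyl-substituted gallate ring and ring B are far less reactive, the neutral reagent leaves the 4-ether intact, and the bromine makes 27 unable to act as a nucleophile.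

Step 21
Reactants: 25 5,7,3',4'-tetra-O-benzyl-3-O-[3,4,5-tris(benzyloxy)benzoyl]epicatechin-(4β→6)-8-bromo-3,5,7,3',4'-penta-O-benzylcatechin; 27 8-bromo-4β-(2-ethoxyethoxy)-5,7,3',4'-tetra-O-benzyl-3-O-[3,4,5-tris(benzyloxy)benzoyl]epicatechin (1.5 equiv)
Product: 28 8-bromo-5,7,3',4'-tetra-O-benzyl-3-O-[3,4,5-tris(benzyloxy)benzoyl]epicatechin-(4β→8)-5,7,3',4'-tetra-O-benzyl-3-O-[3,4,5-tris(benzyloxy)benzoyl]epicatechin-(4β→6)-8-bromo-3,5,7,3',4'-penta-O-benzylcatechin
Conditions: TMSOTf (cat.), CH2Cl2, −78 °C → −30 °C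
Reagents that add atoms: none
Why: Friedel–Crafts-type interflavan coupling: the C4 cation from 27 is attacked by C8 of the middle unit of 25, the only unhindered free ring A carbon (the lower C8 is brominated, the middle C6 lies between two benzyloxy groups). The 3-O-acyl group on the α face can bridge to C4 as a dioxolanylium ion, so attack comes from the β face and sets C4 of the top unit trans to O3, and the bromine on 27 stops the donor from adding to itself.

Step 22
Reactants: 28 8-bromo-5,7,3',4'-tetra-O-benzyl-3-O-[3,4,5-tris(benzyloxy)benzoyl]epicatechin-(4β→8)-5,7,3',4'-tetra-O-benzyl-3-O-[3,4,5-tris(benzyloxy)benzoyl]epicatechin-(4β→6)-8-bromo-3,5,7,3',4'-penta-O-benzylcatechin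
Product: 29 epicatechin 3-O-gallate-(4β→8)-epicatechin 3-O-gallate-(4β→6)-catechin (CNP0154615.1)
Conditions: H2 (1 atm), Pd(OH)2/C, Et3N (2.0 equiv), THF/MeOH/H2O, rt; filtration under argon, Sephadex LH-20, lyophilisation
Reagents that add atoms: none
Why: Hydrogenolysis removes the nineteen benzyl groups and both aryl bromines in one operation; the esters, the benzylic ring C ethers and the interflavan bonds are not expected to be hydrogenolysed under these mild conditions, and the two equivalents of amine take up the HBr as it forms so that the free polyphenol never meets strong acid.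

## Compound list

1 | (−)-epicatechin, (2R,3R)-2-(3,4-dihydroxyphenyl)chroman-3,5,7-triol | O[C@@H]1Cc2c(O)cc(O)cc2O[C@@H]1c1ccc(O)c(O)c1 | starting material
2 | 5,7,3',4'-tetra-O-benzyl-(−)-epicatechin | O[C@@H]1Cc2c(OCc9ccccc9)cc(OCc9ccccc9)cc2O[C@@H]1c1ccc(OCc9ccccc9)c(OCc9ccccc9)c1 | intermediate
3 | 4β-(2-ethoxyethoxy)-5,7,3',4'-tetra-O-benzylepicatechin (2,3-cis, 3,4-trans, 3-OH free) | c1c(OCc9ccccc9)cc(OCc9ccccc9)c2c1O[C@H](c7ccc(OCc9ccccc9)c(OCc9ccccc9)c7)[C@H](O)[C@H]2OCCOCC | intermediate
4 | 4β-(2-ethoxyethoxy)-3-O-TBS-5,7,3',4'-tetra-O-benzylepicatechin (2,3-cis, 3,4-trans) | c1c(OCc9ccccc9)cc(OCc9ccccc9)c2c1O[C@H](c7ccc(OCc9ccccc9)c(OCc9ccccc9)c7)[C@H](O[Si](C)(C)C(C)(C)C)[C@H]2OCCOCC | intermediate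
5 | 3,5-bis(benzyloxy)phenol | Oc1cc(OCc2ccccc2)cc(OCc2ccccc2)c1 | starting material
6 | 1-(allyloxy)-3,5-bis(benzyloxy)benzene | C=CCOc1cc(OCc2ccccc2)cc(OCc2ccccc2)c1 | intermediate
7 | 6-allyl-3,5-bis(benzyloxy)cyclohexa-2,4-dien-1-one (racemic; forms in the flask in step 5) | C=CCC1C(=O)C=C(OCc2ccccc2)C=C1OCc1ccccc1 | intermediate
8 | 2-allyl-3,5-bis(benzyloxy)phenol | C=CCc1c(O)cc(OCc2ccccc2)cc1OCc1ccccc1 | intermediate
9 | [2-allyl-3,5-bis(benzyloxy)phenoxy]triisopropylsilane | C=CCc1c(O[Si](C(C)C)(C(C)C)C(C)C)cc(OCc2ccccc2)cc1OCc1ccccc1 | intermediate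
10 | 3-O-TBS-5,7,3',4'-tetra-O-benzylepicatechin carrying at C4β a 3-allyl-2,6-bis(benzyloxy)-4-(triisopropylsilyloxy)phenyl group | c1c(OCc9ccccc9)cc(OCc9ccccc9)c2c1O[C@H](c7ccc(OCc9ccccc9)c(OCc9ccccc9)c7)[C@H](O[Si](C)(C)C(C)(C)C)[C@H]2c3c(OCc9ccccc9)cc(O[Si](C(C)C)(C(C)C)C(C)C)c(CC=C)c3OCc9ccccc9 | intermediate
11 | 3-O-TBS-5,7,3',4'-tetra-O-benzylepicatechin carrying at C4β a 3-allyl-2,6-bis(benzyloxy)-4-hydroxyphenyl group | c1c(OCc9ccccc9)cc(OCc9ccccc9)c2c1O[C@H](c7ccc(OCc9ccccc9)c(OCc9ccccc9)c7)[C@H](O[Si](C)(C)C(C)(C)C)[C@H]2c3c(OCc9ccccc9)cc(O)c(CC=C)c3OCc9ccccc9 | intermediate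
12 | 3-O-TBS-5,7,3',4'-tetra-O-benzylepicatechin carrying at C4β a 3-allyl-5-bromo-2,6-bis(benzyloxy)-4-hydroxyphenyl group | c1c(OCc9ccccc9)cc(OCc9ccccc9)c2c1O[C@H](c7ccc(OCc9ccccc9)c(OCc9ccccc9)c7)[C@H](O[Si](C)(C)C(C)(C)C)[C@H]2c3c(OCc9ccccc9)c(Br)c(O)c(CC=C)c3OCc9ccccc9 | intermediate
13 | 3,4-bis(benzyloxy)benzoic acid | OC(=O)c1ccc(OCc2ccccc2)c(OCc2ccccc2)c1 | starting material
14 | 3,4-bis(benzyloxy)benzoyl chloride | ClC(=O)c1ccc(OCc2ccccc2)c(OCc2ccccc2)c1 | intermediate
15 | 3-O-TBS-5,7,3',4'-tetra-O-benzylepicatechin carrying at C4β a 3-allyl-5-bromo-2,6-bis(benzyloxy)-4-[3,4-bis(benzyloxy)benzoyloxy]phenyl group | c1c(OCc9ccccc9)cc(OCc9ccccc9)c2c1O[C@H](c7ccc(OCc9ccccc9)c(OCc9ccccc9)c7)[C@H](O[Si](C)(C)C(C)(C)C)[C@H]2c3c(OCc9ccccc9)c(Br)c(OC(=O)c7ccc(OCc9ccccc9)c(OCc9ccccc9)c7)c(CC=C)c3OCc9ccccc9 | intermediate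
16 | 3-O-TBS-5,7,3',4'-tetra-O-benzylepicatechin carrying at C4β a 3-bromo-2,6-bis(benzyloxy)-4-[3,4-bis(benzyloxy)benzoyloxy]-5-(2,3-dihydroxypropyl)phenyl group (both carbinol epimers; forms in the flask in step 12) | c1c(OCc9ccccc9)cc(OCc9ccccc9)c2c1O[C@H](c7ccc(OCc9ccccc9)c(OCc9ccccc9)c7)[C@H](O[Si](C)(C)C(C)(C)C)[C@H]2c3c(OCc9ccccc9)c(Br)c(OC(=O)c7ccc(OCc9ccccc9)c(OCc9ccccc9)c7)c(CC(O)CO)c3OCc9ccccc9 | intermediate
17 | 3-O-TBS-5,7,3',4'-tetra-O-benzylepicatechin carrying at C4β a 3-bromo-2,6-bis(benzyloxy)-4-[3,4-bis(benzyloxy)benzoyloxy]-5-(2-oxoethyl)phenyl group | c1c(OCc9ccccc9)cc(OCc9ccccc9)c2c1O[C@H](c7ccc(OCc9ccccc9)c(OCc9ccccc9)c7)[C@H](O[Si](C)(C)C(C)(C)C)[C@H]2c3c(OCc9ccccc9)c(Br)c(OC(=O)c7ccc(OCc9ccccc9)c(OCc9ccccc9)c7)c(CC=O)c3OCc9ccccc9 | intermediate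
18 | 3-O-TBS-5,7,3',4'-tetra-O-benzylepicatechin-(4β→6)-8-bromo-5,7-bis(benzyloxy)-2-[3,4-bis(benzyloxy)phenyl]-4H-chromene | c1c(OCc9ccccc9)cc(OCc9ccccc9)c2c1O[C@H](c7ccc(OCc9ccccc9)c(OCc9ccccc9)c7)[C@H](O[Si](C)(C)C(C)(C)C)[C@H]2c3c(OCc9ccccc9)c(Br)c4c(c3OCc9ccccc9)CC=C(c7ccc(OCc9ccccc9)c(OCc9ccccc9)c7)O4 | intermediate
19 | isopinocampheyl[(2S,3S)-flavan-3-yl]borane of the lower unit, boron on C3 trans to the 2-aryl group (forms in the flask in step 14) | c1c(OCc9ccccc9)cc(OCc9ccccc9)c2c1O[C@H](c7ccc(OCc9ccccc9)c(OCc9ccccc9)c7)[C@H](O[Si](C)(C)C(C)(C)C)[C@H]2c3c(OCc9ccccc9)c(Br)c4c(c3OCc9ccccc9)C[C@H]([BH][C@@H]5C[C@@H]6C[C@H]([C@H]5C)C6(C)C)[C@@H](c7ccc(OCc9ccccc9)c(OCc9ccccc9)c7)O4 | intermediate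
20 | 3-O-TBS-5,7,3',4'-tetra-O-benzylepicatechin-(4β→6)-8-bromo-5,7,3',4'-tetra-O-benzyl-(2R,3S)-catechin, lower 3-OH free | c1c(OCc9ccccc9)cc(OCc9ccccc9)c2c1O[C@H](c7ccc(OCc9ccccc9)c(OCc9ccccc9)c7)[C@H](O[Si](C)(C)C(C)(C)C)[C@H]2c3c(OCc9ccccc9)c(Br)c4c(c3OCc9ccccc9)C[C@H](O)[C@@H](c7ccc(OCc9ccccc9)c(OCc9ccccc9)c7)O4 | intermediate
21 | 3-O-TBS-5,7,3',4'-tetra-O-benzylepicatechin-(4β→6)-8-bromo-3,5,7,3',4'-penta-O-benzylcatechin | c1c(OCc9ccccc9)cc(OCc9ccccc9)c2c1O[C@H](c7ccc(OCc9ccccc9)c(OCc9ccccc9)c7)[C@H](O[Si](C)(C)C(C)(C)C)[C@H]2c3c(OCc9ccccc9)c(Br)c4c(c3OCc9ccccc9)C[C@H](OCc9ccccc9)[C@@H](c7ccc(OCc9ccccc9)c(OCc9ccccc9)c7)O4 | intermediate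
22 | 5,7,3',4'-tetra-O-benzylepicatechin-(4β→6)-8-bromo-3,5,7,3',4'-penta-O-benzylcatechin, middle 3-OH free | c1c(OCc9ccccc9)cc(OCc9ccccc9)c2c1O[C@H](c7ccc(OCc9ccccc9)c(OCc9ccccc9)c7)[C@H](O)[C@H]2c3c(OCc9ccccc9)c(Br)c4c(c3OCc9ccccc9)C[C@H](OCc9ccccc9)[C@@H](c7ccc(OCc9ccccc9)c(OCc9ccccc9)c7)O4 | intermediate
23 | 3,4,5-tris(benzyloxy)benzoic acid | OC(=O)c1cc(OCc2ccccc2)c(OCc2ccccc2)c(OCc2ccccc2)c1 | starting material
24 | 3,4,5-tris(benzyloxy)benzoyl chloride | ClC(=O)c1cc(OCc2ccccc2)c(OCc2ccccc2)c(OCc2ccccc2)c1 | intermediate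
25 | 5,7,3',4'-tetra-O-benzyl-3-O-[3,4,5-tris(benzyloxy)benzoyl]epicatechin-(4β→6)-8-bromo-3,5,7,3',4'-penta-O-benzylcatechin | c1c(OCc9ccccc9)cc(OCc9ccccc9)c2c1O[C@H](c7ccc(OCc9ccccc9)c(OCc9ccccc9)c7)[C@H](OC(=O)c7cc(OCc9ccccc9)c(OCc9ccccc9)c(OCc9ccccc9)c7)[C@H]2c3c(OCc9ccccc9)c(Br)c4c(c3OCc9ccccc9)C[C@H](OCc9ccccc9)[C@@H](c7ccc(OCc9ccccc9)c(OCc9ccccc9)c7)O4 | intermediate
26 | 4β-(2-ethoxyethoxy)-5,7,3',4'-tetra-O-benzyl-3-O-[3,4,5-tris(benzyloxy)benzoyl]epicatechin | c1c(OCc9ccccc9)cc(OCc9ccccc9)c2c1O[C@H](c7ccc(OCc9ccccc9)c(OCc9ccccc9)c7)[C@H](OC(=O)c7cc(OCc9ccccc9)c(OCc9ccccc9)c(OCc9ccccc9)c7)[C@H]2OCCOCC | intermediate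
27 | 8-bromo-4β-(2-ethoxyethoxy)-5,7,3',4'-tetra-O-benzyl-3-O-[3,4,5-tris(benzyloxy)benzoyl]epicatechin | Brc1c(OCc9ccccc9)cc(OCc9ccccc9)c2c1O[C@H](c7ccc(OCc9ccccc9)c(OCc9ccccc9)c7)[C@H](OC(=O)c7cc(OCc9ccccc9)c(OCc9ccccc9)c(OCc9ccccc9)c7)[C@H]2OCCOCC | intermediate
28 | fully protected trimer: 8-bromo-tetra-O-benzylepicatechin 3-O-[tris(benzyloxy)benzoate]-(4β→8)-tetra-O-benzylepicatechin 3-O-[tris(benzyloxy)benzoate]-(4β→6)-8-bromo-penta-O-benzylcatechin | O=C(O[C@@H]1[C@@H](c2c(OCc9ccccc9)cc(OCc9ccccc9)c3c2O[C@H](c7ccc(OCc9ccccc9)c(OCc9ccccc9)c7)[C@H](OC(=O)c7cc(OCc9ccccc9)c(OCc9ccccc9)c(OCc9ccccc9)c7)[C@H]3c4c(OCc9ccccc9)c(Br)c5c(c4OCc9ccccc9)C[C@H](OCc9ccccc9)[C@@H](c7ccc(OCc9ccccc9)c(OCc9ccccc9)c7)O5)c6c(OCc9ccccc9)cc(OCc9ccccc9)c(Br)c6O[C@@H]1c8ccc(OCc9ccccc9)c(OCc9ccccc9)c8)c8cc(OCc9ccccc9)c(OCc9ccccc9)c(OCc9ccccc9)c8 | intermediate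
29 | epicatechin 3-O-gallate-(4β→8)-epicatechin 3-O-gallate-(4β→6)-catechin (CNP0154615.1) | O=C(O[C@@H]1[C@@H](c2c(O)cc(O)c3c2O[C@H](c2ccc(O)c(O)c2)[C@H](OC(=O)c2cc(O)c(O)c(O)c2)[C@H]3c2c(O)cc3c(c2O)C[C@H](O)[C@@H](c2ccc(O)c(O)c2)O3)c2c(O)cc(O)cc2O[C@@H]1c1ccc(O)c(O)c1)c1cc(O)c(O)c(O)c1 | target

## Step count and least certain steps

Total: 22 steps. Longest linear sequence: 15 steps (1 → 2 → 3 → 4 → 10 → 11 → 12 → 15 → 17 → 18 → 20 → 21 → 22 → 25 → 28 → 29). Steps 4–6, 10, 17 and 19–20 lie on side branches.

**Step 13 (key step).**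
- What may go wrong: the ester carbonyl sits between a bromine and the acetaldehyde-bearing carbon, so the ketyl may be reduced further to the alcohol or dimerise to a pinacol before it finds the ester. The arylacetaldehyde may enolise and condense on the Lewis-acidic titanium salts. The metal may also cleave the C–Br bond or the aryl ester C–O bond, and the enol ether may hydrolyse on work-up.
- Fallback: it sets out from 15 and returns at 18. The ester carbonyl of 15 is methylenated with Cp2TiMe2 in toluene at 70 °C to give the aryl 1-arylvinyl ether F1. Ring-closing metathesis of F1 between the vinyl ether and the allyl group, with the second-generation Grubbs catalyst (H2IMes)(PCy3)Cl2Ru=CHPh in toluene at 70 °C, forms C2=C3 with loss of ethene and gives 18. Both reactions are known for making cyclic enol ethers from olefinic esters, and the route continues with step 14.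

**Step 7.**
- What may go wrong: attack of the cation on the arene carbon next to the silyloxy group, a second alkylation of the product, oligomerisation of 4 through its own C8, and partial loss of silyl groups under the triflate.
- Fallback: it sets out from 4 and returns at 11, and it removes the regiochemical question by symmetry. Cation formation from 4 with BF3·OEt2 in THF/CH2Cl2 in the presence of a large excess of phloroglucinol gives 4β-(2,4,6-trihydroxyphenyl)-3-O-TBS-5,7,3',4'-tetra-O-benzylepicatechin F2, in which all three arene carbons were equivalent. TIPSCl and imidazole silylate the least hindered, para hydroxyl to give the 4-silyl ether F3. BnBr and K2CO3 in acetone benzylate the two flanking hydroxyls to give F4. TBAF at 0 °C frees the para phenol F5, allyl bromide and K2CO3 give the allyl ether F6, and Claisen rearrangement of F6 in PhNEt2 at 190 °C gives 11.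

**Step 9.**
- What may go wrong: bromination of ring A of the middle unit (C8 or C6), which is also a trialkoxybenzene, over-bromination, or addition to the allyl group.
- Fallback: it sets out from 8 and returns at 12, and it moves the bromination to the monomer, where no second electron-rich ring is present. NBS with catalytic i-Pr2NH in CH2Cl2 brominates 8 ortho to the hydroxyl to give 2-allyl-6-bromo-3,5-bis(benzyloxy)phenol F7, separated if needed from any para isomer. F7, which has a single free carbon, is then coupled in excess with 4 under BF3·OEt2 in CH2Cl2 at −40 °C, 4 being added slowly, to give 12 directly. The price is a less nucleophilic arene, which the excess has to make up for.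

**Step 14.**
- What may go wrong: poor facial selectivity, because the ring oxygen and the fused benzene ring make the alkene differ from the carbocyclic models; slow addition of the bulky borane to a hindered enol ether; β-elimination of the β-aryloxy borane with opening of ring C.
- Fallback: it sets out from 18 and returns at 20, and it gives up reagent control. BH3·THF at 0 °C followed by NaOH/H2O2 adds with the same regiochemistry and syn course and gives both 2,3-trans alcohols, 20 and its lower-unit (2S,3R) isomer F8. Because the middle unit is chiral these are diastereomers and are separated by chromatography; 20 goes on to step 15.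

**Step 21.**
- What may go wrong: slow ionisation of the acyl-substituted donor, attack at C6 of the middle unit instead of C8, slow reaction of the large nucleophile, and acid-induced fission of the existing interflavan bond with scrambling of units.
- Fallback: it sets out from 27 and returns at 28, and it changes the mode of activation from an oxophilic acid to a thiophilic metal salt. Exchange of the 4-alkoxy group of 27 with thiophenol under BF3·OEt2 at −78 °C gives 8-bromo-4β-(phenylthio)-5,7,3',4'-tetra-O-benzyl-3-O-[3,4,5-tris(benzyloxy)benzoyl]epicatechin F9. F9 is coupled with 25 by AgBF4 in THF at 0 °C in the presence of 2,6-di-tert-butylpyridine, conditions under which no strong acid is free, to give 28.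

Further compounds

F1 | step 13 | 3-O-TBS-5,7,3',4'-tetra-O-benzylepicatechin carrying at C4β a 3-allyl-5-bromo-2,6-bis(benzyloxy)-4-{1-[3,4-bis(benzyloxy)phenyl]vinyloxy}phenyl group | c1c(OCc9ccccc9)cc(OCc9ccccc9)c2c1O[C@H](c7ccc(OCc9ccccc9)c(OCc9ccccc9)c7)[C@H](O[Si](C)(C)C(C)(C)C)[C@H]2c3c(OCc9ccccc9)c(Br)c(OC(=C)c7ccc(OCc9ccccc9)c(OCc9ccccc9)c7)c(CC=C)c3OCc9ccccc9
F2 | step 7 | 4β-(2,4,6-trihydroxyphenyl)-3-O-TBS-5,7,3',4'-tetra-O-benzylepicatechin | c1c(OCc9ccccc9)cc(OCc9ccccc9)c2c1O[C@H](c7ccc(OCc9ccccc9)c(OCc9ccccc9)c7)[C@H](O[Si](C)(C)C(C)(C)C)[C@H]2c3c(O)cc(O)cc3O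
F3 | step 7 | 4β-[2,6-dihydroxy-4-(triisopropylsilyloxy)phenyl]-3-O-TBS-5,7,3',4'-tetra-O-benzylepicatechin | c1c(OCc9ccccc9)cc(OCc9ccccc9)c2c1O[C@H](c7ccc(OCc9ccccc9)c(OCc9ccccc9)c7)[C@H](O[Si](C)(C)C(C)(C)C)[C@H]2c3c(O)cc(O[Si](C(C)C)(C(C)C)C(C)C)cc3O
F4 | step 7 | 4β-[2,6-bis(benzyloxy)-4-(triisopropylsilyloxy)phenyl]-3-O-TBS-5,7,3',4'-tetra-O-benzylepicatechin | c1c(OCc9ccccc9)cc(OCc9ccccc9)c2c1O[C@H](c7ccc(OCc9ccccc9)c(OCc9ccccc9)c7)[C@H](O[Si](C)(C)C(C)(C)C)[C@H]2c3c(OCc9ccccc9)cc(O[Si](C(C)C)(C(C)C)C(C)C)cc3OCc9ccccc9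
F5 | step 7 | 4β-[2,6-bis(benzyloxy)-4-hydroxyphenyl]-3-O-TBS-5,7,3',4'-tetra-O-benzylepicatechin | c1c(OCc9ccccc9)cc(OCc9ccccc9)c2c1O[C@H](c7ccc(OCc9ccccc9)c(OCc9ccccc9)c7)[C@H](O[Si](C)(C)C(C)(C)C)[C@H]2c3c(OCc9ccccc9)cc(O)cc3OCc9ccccc9
F6 | step 7 | 4β-[4-(allyloxy)-2,6-bis(benzyloxy)phenyl]-3-O-TBS-5,7,3',4'-tetra-O-benzylepicatechin | c1c(OCc9ccccc9)cc(OCc9ccccc9)c2c1O[C@H](c7ccc(OCc9ccccc9)c(OCc9ccccc9)c7)[C@H](O[Si](C)(C)C(C)(C)C)[C@H]2c3c(OCc9ccccc9)cc(OCC=C)cc3OCc9ccccc9
F7 | step 9 | 2-allyl-6-bromo-3,5-bis(benzyloxy)phenol | C=CCc1c(O)c(Br)c(OCc2ccccc2)cc1OCc1ccccc1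
F8 | step 14 | lower-unit (2S,3R) isomer of 20 | c1c(OCc9ccccc9)cc(OCc9ccccc9)c2c1O[C@H](c7ccc(OCc9ccccc9)c(OCc9ccccc9)c7)[C@H](O[Si](C)(C)C(C)(C)C)[C@H]2c3c(OCc9ccccc9)c(Br)c4c(c3OCc9ccccc9)C[C@@H](O)[C@H](c7ccc(OCc9ccccc9)c(OCc9ccccc9)c7)O4
F9 | step 21 | 8-bromo-4β-(phenylthio)-5,7,3',4'-tetra-O-benzyl-3-O-[3,4,5-tris(benzyloxy)benzoyl]epicatechin | Brc1c(OCc9ccccc9)cc(OCc9ccccc9)c2c1O[C@H](c7ccc(OCc9ccccc9)c(OCc9ccccc9)c7)[C@H](OC(=O)c7cc(OCc9ccccc9)c(OCc9ccccc9)c(OCc9ccccc9)c7)[C@H]2Sc3ccccc3
A1 | alternative 1 | 3-(middle-unit-8-yl)-4,6-bis(benzyloxy)indan-1-one, the middle unit being 4β-(2-ethoxyethoxy)-3-O-TBS-5,7,3',4'-tetra-O-benzylepicatechin | O=C1C[C@@H](c3c(OCc9ccccc9)cc(OCc9ccccc9)c4c3O[C@H](c7ccc(OCc9ccccc9)c(OCc9ccccc9)c7)[C@H](O[Si](C)(C)C(C)(C)C)[C@H]4OCCOCC)c2c(OCc9ccccc9)cc(OCc9ccccc9)cc21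
A2 | alternative 1 | 4-(middle-unit-8-yl)-5,7-bis(benzyloxy)chroman-2-one | O=C1C[C@@H](c3c(OCc9ccccc9)cc(OCc9ccccc9)c4c3O[C@H](c7ccc(OCc9ccccc9)c(OCc9ccccc9)c7)[C@H](O[Si](C)(C)C(C)(C)C)[C@H]4OCCOCC)c2c(OCc9ccccc9)cc(OCc9ccccc9)cc2O1
A3 | alternative 2 | 3,5-bis(benzyloxy)phenyl ether of a 1-[3,4-bis(benzyloxy)phenyl]-2,3-epoxypropan-1-ol whose trans-epoxide carbon C3 bears the 8-bromo-penta-O-benzylcatechin-6-yl group | c1c(OCc9ccccc9)cc(OCc9ccccc9)cc1O[C@H](c7ccc(OCc9ccccc9)c(OCc9ccccc9)c7)[C@@H]5O[C@H]5c3c(OCc9ccccc9)c(Br)c4c(c3OCc9ccccc9)C[C@H](OCc9ccccc9)[C@@H](c7ccc(OCc9ccccc9)c(OCc9ccccc9)c7)O4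
A4 | alternative 2 | 5,7,3',4'-tetra-O-benzylepicatechin-(4β→6)-8-bromo-3,5,7,3',4'-penta-O-benzylcatechin with free middle 3-OH (identical with 22) | c1c(OCc9ccccc9)cc(OCc9ccccc9)c2c1O[C@H](c7ccc(OCc9ccccc9)c(OCc9ccccc9)c7)[C@H](O)[C@H]2c3c(OCc9ccccc9)c(Br)c4c(c3OCc9ccccc9)C[C@H](OCc9ccccc9)[C@@H](c7ccc(OCc9ccccc9)c(OCc9ccccc9)c7)O4
A5 | alternative 3 | 3-O-TBS-5,7,3',4'-tetra-O-benzylepicatechin carrying at C4β a 3-bromo-2,6-bis(benzyloxy)phenyl group whose 4-oxygen is etherified with 1-[3,4-bis(benzyloxy)phenyl]-2,3-epoxypropan-1-ol (terminal epoxide) | c1c(OCc9ccccc9)cc(OCc9ccccc9)c2c1O[C@H](c7ccc(OCc9ccccc9)c(OCc9ccccc9)c7)[C@H](O[Si](C)(C)C(C)(C)C)[C@H]2c3c(OCc9ccccc9)c(Br)c(O[C@H](c7ccc(OCc9ccccc9)c(OCc9ccccc9)c7)[C@@H]5CO5)cc3OCc9ccccc9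
A6 | alternative 3 | 3-O-TBS-5,7,3',4'-tetra-O-benzylepicatechin-(4β→6)-8-bromo-5,7,3',4'-tetra-O-benzylcatechin with free lower 3-OH (identical with 20) | c1c(OCc9ccccc9)cc(OCc9ccccc9)c2c1O[C@H](c7ccc(OCc9ccccc9)c(OCc9ccccc9)c7)[C@H](O[Si](C)(C)C(C)(C)C)[C@H]2c3c(OCc9ccccc9)c(Br)c4c(c3OCc9ccccc9)C[C@H](O)[C@@H](c7ccc(OCc9ccccc9)c(OCc9ccccc9)c7)O4
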